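**Plan**
1. Retrosynthesis: the two silyl ethers come off last, the Cα ketone is taken back to a benzylic carbinol and the Cγ CH2OH to an N-acyl carbonyl. The Cα–Cβ bond is then cut as an aldol, and the imide is cut at its N–acyl bond and at the phenol O–CH2 bond.
2. Enabling feature: Cβ carries the guaiacyl ether oxygen and lies between the aryl-ketone carbon Cα and the hydroxymethyl carbon Cγ. It is therefore the α-carbon of an aryloxyacetic acid whose carboxyl carbon is Cγ, and Cα, a ketone in the target, can pass through a throw-away carbinol.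
3. Forward: dihydroconiferyl alcohol → aryloxyacetic acid → (R)-4-benzyloxazolidinone imide, which is joined to O-silyl syringaldehyde in one acyclic C–C bond formation (no ring is formed anywhere). Reduction at Cγ, benzylic oxidation at Cα and desilylation follow.
4. Stereochemistry: the single stereocentre of the target (Cβ, S) comes from the auxiliary through the Z boron enolate; the carbinol centre made with it is erased by oxidation.

Key step: step 6

Remark: Cα, Cβ and Cγ denote the ketone carbon, the aryloxy-bearing stereocentre and the CH2OH carbon of the three-carbon chain; TBS = tert-butyldimethylsilyl; compounds 1, 2, 6 and 9 are taken as purchased.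

**Step 1**
Reactants: 1 dihydroconiferyl alcohol [4-(3-hydroxypropyl)-2-methoxyphenol]; 2 ethyl bromoacetate
Product: 3 ethyl [4-(3-hydroxypropyl)-2-methoxyphenoxy]acetate
Conditions: K2CO3, acetone, reflux
Reagents that add atoms: none
Why: Williamson ether synthesis; carbonate deprotonates only the phenol, so SN2 displacement of the α-bromo ester should give the aryl ether and leave the primary alcohol free.

**Step 2**
Reactants: 3 ethyl [4-(3-hydroxypropyl)-2-methoxyphenoxy]acetate
Product: 4 ethyl {4-[3-(tert-butyldimethylsilyloxy)propyl]-2-methoxyphenoxy}acetate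
Conditions: TBSCl, imidazole, DMF, 0 °C → rt
Reagents that add atoms: tert-butyldimethylsilyl chloride, CC(C)(C)[Si](C)(C)Cl
Why: Imidazole-promoted silylation of the only hydroxyl masks the side-chain alcohol against the later acylation, boron triflate and oxidant.

**Step 3**
Reactants: 4 ethyl {4-[3-(tert-butyldimethylsilyloxy)propyl]-2-methoxyphenoxy}acetate
Product: 5 {4-[3-(tert-butyldimethylsilyloxy)propyl]-2-methoxyphenoxy}acetic acid
Conditions: LiOH·H2O, THF/H2O, 0 °C → rt; cold 1 M HCl to pH 3–4
Reagents that add atoms: lithium hydroxide (aqueous), [Li+].[OH-]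
Why: Ester saponification with hydroxide is compatible with the primary silyl ether and the aryl ether, and brief cold acidification should release the acid without desilylation.

**Step 4**
Reactants: 5 {4-[3-(tert-butyldimethylsilyloxy)propyl]-2-methoxyphenoxy}acetic acid; 6 (R)-4-benzyl-2-oxazolidinone
Product: 8 (R)-4-benzyl-3-({4-[3-(tert-butyldimethylsilyloxy)propyl]-2-methoxyphenoxy}acetyl)oxazolidin-2-one, via mixed pivalic anhydride 7 (not isolated)
Conditions: PivCl, Et3N, THF, −20 °C; then LiCl, 6, −20 °C → rt
Reagents that add atoms: none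
Why: N-acylation of an oxazolidinone through a mixed pivalic anhydride, in which the LiCl-activated oxazolidinone attacks the unhindered, more electrophilic aryloxyacetyl carbonyl and the auxiliary stereocentre is untouched.

**Step 5**
Reactants: 9 syringaldehyde (4-hydroxy-3,5-dimethoxybenzaldehyde)
Product: 10 4-(tert-butyldimethylsilyloxy)-3,5-dimethoxybenzaldehyde
Conditions: TBSCl, imidazole, DMF, rt
Reagents that add atoms: tert-butyldimethylsilyl chloride, CC(C)(C)[Si](C)(C)Cl
Why: Phenol silylation removes the acidic OH that would quench the boron enolate and that would divert the later quinone oxidation towards quinone methides.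

**Step 6**
Reactants: 8 (R)-4-benzyl-3-({4-[3-(tert-butyldimethylsilyloxy)propyl]-2-methoxyphenoxy}acetyl)oxazolidin-2-one; 10 4-(tert-butyldimethylsilyloxy)-3,5-dimethoxybenzaldehyde
Product: 13 (R)-4-benzyl-3-[(2R,3S)-3-[4-(tert-butyldimethylsilyloxy)-3,5-dimethoxyphenyl]-2-{4-[3-(tert-butyldimethylsilyloxy)propyl]-2-methoxyphenoxy}-3-hydroxypropanoyl]oxazolidin-2-one, via Z dibutylboron enolate 11 (not isolated), via dibutylboron aldolate 12 (not isolated)
Conditions: Bu2BOTf, iPr2NEt, CH2Cl2, −78 → 0 °C; then 10, −78 → 0 °C; pH 7 buffer, MeOH, 30% H2O2, 0 °C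
Reagents that add atoms: none
Why: Bu2BOTf activates the imide carbonyl and Hünig's base removes the α-proton to give the Z(O) boron enolate 11, which adds to the boron-bound aldehyde through a closed Zimmerman–Traxler chair to give aldolate 12, released as 13 on oxidative work-up; this is the Evans boron-mediated syn aldol as practised with alkoxy- and aryloxyacetyl oxazolidinones and aromatic aldehydes. No ring is closed and one skeletal bond, Cα–Cβ, is formed. Cβ (C2 of the acyl chain, R at the imide stage, which becomes S once the carboxyl is CH2OH and Cα a ketone) is controlled by the (R)-benzyl group of the auxiliary, which in the dipole-opposed, non-chelated imide conformation blocks one face of the enolate. The Cα carbinol (3S) follows from the Z geometry with the aryl group equatorial in the chair and is sacrificial. The selectivity that matters is the π-facial selectivity of the enolate, secured by the tight chair with short B–O bonds and by the inability of dialkylboron to chelate the ring carbonyl, whereas syn/anti leakage would be harmless because Cα is later oxidised. The aldehyde cannot enolise and its phenol is silylated, so neither self-condensation nor protonation of the enolate should compete.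

**Step 7**
Reactants: 13 the (2R,3S) syn aldol imide
Product: 14 (1S,2S)-1-[4-(tert-butyldimethylsilyloxy)-3,5-dimethoxyphenyl]-2-{4-[3-(tert-butyldimethylsilyloxy)propyl]-2-methoxyphenoxy}propane-1,3-diol
Conditions: LiBH4, H2O (1 equiv), THF, 0 °C
Reagents that add atoms: none
Why: Reductive cleavage of an N-acyl oxazolidinone with LiBH4 reduces the exocyclic carbonyl to the Cγ primary alcohol and releases the auxiliary, without touching silyl ethers or either stereocentre.

**Step 8**
Reactants: 14 the (1S,2S) 1,3-diol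
Product: 15 (S)-1-[4-(tert-butyldimethylsilyloxy)-3,5-dimethoxyphenyl]-2-{4-[3-(tert-butyldimethylsilyloxy)propyl]-2-methoxyphenoxy}-3-hydroxypropan-1-one
Conditions: DDQ (1.2 equiv), CH2Cl2 (dry), 0 °C → rt
Reagents that add atoms: none
Why: DDQ dehydrogenation of an electron-rich benzylic alcohol, the established chemoselective Cα oxidation of β-aryl ether 1,3-diols, should proceed by hydride abstraction from the carbinol C–H activated by the para-silyloxy ring and leave the primary alcohol and the Cβ–H (hence the S centre) untouched.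

**Step 9**
Reactants: 15 the bis-silylated (S)-ketone
Product: 16 (S)-3-hydroxy-1-(4-hydroxy-3,5-dimethoxyphenyl)-2-[4-(3-hydroxypropyl)-2-methoxyphenoxy]propan-1-one (CNP0283847.1)
Conditions: HF·pyridine, pyridine, THF, 0 °C → rt
Reagents that add atoms: none
Why: Fluoride-mediated desilylation under mildly acidic, pyridine-buffered conditions should cleave both the primary alkyl silyl ether and the para-acyl-activated aryl silyl ether without enolising the α-aryloxy-β-hydroxy ketone, so Cβ stays S.

**Compound list**
1 | dihydroconiferyl alcohol, 4-(3-hydroxypropyl)-2-methoxyphenol | COc1cc(CCCO)ccc1O | starting material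
2 | ethyl bromoacetate | CCOC(=O)CBr | starting material
3 | ethyl [4-(3-hydroxypropyl)-2-methoxyphenoxy]acetate | CCOC(=O)COc1ccc(CCCO)cc1OC | intermediate
4 | ethyl {4-[3-(tert-butyldimethylsilyloxy)propyl]-2-methoxyphenoxy}acetate | CCOC(=O)COc1ccc(CCCO[Si](C)(C)C(C)(C)C)cc1OC | intermediate
5 | {4-[3-(tert-butyldimethylsilyloxy)propyl]-2-methoxyphenoxy}acetic acid | OC(=O)COc1ccc(CCCO[Si](C)(C)C(C)(C)C)cc1OC | intermediate
6 | (R)-4-benzyl-2-oxazolidinone | O=C1N[C@H](Cc2ccccc2)CO1 | starting material
7 | mixed anhydride of acid 5 and pivalic acid (not isolated) | CC(C)(C)C(=O)OC(=O)COc1ccc(CCCO[Si](C)(C)C(C)(C)C)cc1OC | intermediate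
8 | (R)-4-benzyl-3-({4-[3-(tert-butyldimethylsilyloxy)propyl]-2-methoxyphenoxy}acetyl)oxazolidin-2-one | COc1cc(CCCO[Si](C)(C)C(C)(C)C)ccc1OCC(=O)N1[C@H](Cc2ccccc2)COC1=O | intermediate
9 | syringaldehyde, 4-hydroxy-3,5-dimethoxybenzaldehyde | COc1cc(C=O)cc(OC)c1O | starting material
10 | 4-(tert-butyldimethylsilyloxy)-3,5-dimethoxybenzaldehyde | COc1cc(C=O)cc(OC)c1O[Si](C)(C)C(C)(C)C | intermediate
11 | Z(O) dibutylboron enolate of imide 8 (not isolated) | COc1cc(CCCO[Si](C)(C)C(C)(C)C)ccc1O/C=C(\OB(CCCC)CCCC)N1[C@H](Cc2ccccc2)COC1=O | intermediate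
12 | O-dibutylboryl aldolate of 13, (2R,3S) (not isolated) | COc1cc(CCCO[Si](C)(C)C(C)(C)C)ccc1O[C@@H](C(=O)N1[C@H](Cc2ccccc2)COC1=O)[C@@H](OB(CCCC)CCCC)c1cc(OC)c(O[Si](C)(C)C(C)(C)C)c(OC)c1 | intermediate
13 | (R)-4-benzyl-3-[(2R,3S)-3-[4-(tert-butyldimethylsilyloxy)-3,5-dimethoxyphenyl]-2-{4-[3-(tert-butyldimethylsilyloxy)propyl]-2-methoxyphenoxy}-3-hydroxypropanoyl]oxazolidin-2-one | COc1cc(CCCO[Si](C)(C)C(C)(C)C)ccc1O[C@@H](C(=O)N1[C@H](Cc2ccccc2)COC1=O)[C@@H](O)c1cc(OC)c(O[Si](C)(C)C(C)(C)C)c(OC)c1 | intermediate
14 | (1S,2S)-1-[4-(tert-butyldimethylsilyloxy)-3,5-dimethoxyphenyl]-2-{4-[3-(tert-butyldimethylsilyloxy)propyl]-2-methoxyphenoxy}propane-1,3-diol | COc1cc(CCCO[Si](C)(C)C(C)(C)C)ccc1O[C@@H](CO)[C@@H](O)c1cc(OC)c(O[Si](C)(C)C(C)(C)C)c(OC)c1 | intermediate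
15 | (S)-1-[4-(tert-butyldimethylsilyloxy)-3,5-dimethoxyphenyl]-2-{4-[3-(tert-butyldimethylsilyloxy)propyl]-2-methoxyphenoxy}-3-hydroxypropan-1-one | COc1cc(CCCO[Si](C)(C)C(C)(C)C)ccc1O[C@@H](CO)C(=O)c1cc(OC)c(O[Si](C)(C)C(C)(C)C)c(OC)c1 | intermediate
16 | (S)-3-hydroxy-1-(4-hydroxy-3,5-dimethoxyphenyl)-2-[4-(3-hydroxypropyl)-2-methoxyphenoxy]propan-1-one | COc1cc(CCCO)ccc1O[C@@H](CO)C(=O)c1cc(OC)c(O)c(OC)c1 | target

**Step count**
Total: 9 steps. Longest linear sequence: 8 steps (steps 1, 2, 3, 4, 6, 7, 8, 9); step 5 is a one-step side branch.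

**Steps most likely to fail**

Step 6. The boron enolate may add only sluggishly to the electron-rich, doubly ortho-substituted aldehyde, leaving the reaction incomplete, or facial control of the aryloxy-substituted enolate may erode. The fallback changes auxiliary and metal. Setting out from acid 5, carbodiimide coupling (EDC·HCl, DMAP, CH2Cl2) with (R)-4-benzylthiazolidine-2-thione should give (R)-4-benzyl-3-({4-[3-(tert-butyldimethylsilyloxy)propyl]-2-methoxyphenoxy}acetyl)thiazolidine-2-thione F1. Its chlorotitanium enolate (TiCl4, iPr2NEt, N-methylpyrrolidinone, CH2Cl2, −78 → 0 °C) should add to aldehyde 10 through the non-chelated chair to give the (2R,3S) syn adduct F2. The thione auxiliary is then displaced reductively with NaBH4 in THF/EtOH, and the route is rejoined at diol 14.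

Step 8. Hydride abstraction may also occur at the benzylic CH2 of the arylpropyl chain on the guaiacyl ring, the oxidation may stall, or the quinone may over-oxidise the product. The fallback replaces chemoselective dehydrogenation by protection and a general oxidant. Setting out from diol 14, silylation of the primary hydroxyl only (TBSCl, imidazole, CH2Cl2, 0 °C) should give (1S,2S)-3-(tert-butyldimethylsilyloxy)-1-[4-(tert-butyldimethylsilyloxy)-3,5-dimethoxyphenyl]-2-{4-[3-(tert-butyldimethylsilyloxy)propyl]-2-methoxyphenoxy}propan-1-ol F3. Dess–Martin oxidation buffered with NaHCO3 should then give the (S)-tris-silylated ketone F4. Global desilylation with HF·pyridine rejoins the route at target 16.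

Step 9. Cleavage of the hindered aryl silyl ether may be incomplete, or the α-aryloxy-β-hydroxy ketone may suffer β-elimination, retro-aldol loss of formaldehyde or epimerisation at Cβ while the silyl groups are removed. The fallback reverses the order so that no ketone is present during desilylation. Setting out from diol 14, both silyl ethers are removed with TBAF buffered with acetic acid in THF to give (1S,2S)-1-(4-hydroxy-3,5-dimethoxyphenyl)-2-[4-(3-hydroxypropyl)-2-methoxyphenoxy]propane-1,3-diol F5. The secondary benzylic alcohol is then oxidised with the acidic aerobic nitroxyl system (catalytic 4-acetamido-TEMPO, HNO3 and HCl, O2, MeCN/H2O, 45 °C), which is known to oxidise the Cα carbinol of β-aryl ether diols in the presence of free phenols and primary alcohols. This rejoins the route at target 16.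

**Further compounds**
F1 | step 6 | (R)-4-benzyl-3-({4-[3-(tert-butyldimethylsilyloxy)propyl]-2-methoxyphenoxy}acetyl)thiazolidine-2-thione | COc1cc(CCCO[Si](C)(C)C(C)(C)C)ccc1OCC(=O)N1[C@H](Cc2ccccc2)CSC1=S
F2 | step 6 | (2R,3S)-1-[(R)-4-benzyl-2-thioxothiazolidin-3-yl]-3-[4-(tert-butyldimethylsilyloxy)-3,5-dimethoxyphenyl]-2-{4-[3-(tert-butyldimethylsilyloxy)propyl]-2-methoxyphenoxy}-3-hydroxypropan-1-one | COc1cc(CCCO[Si](C)(C)C(C)(C)C)ccc1O[C@@H](C(=O)N1[C@H](Cc2ccccc2)CSC1=S)[C@@H](O)c1cc(OC)c(O[Si](C)(C)C(C)(C)C)c(OC)c1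
F3 | step 8 | (1S,2S)-3-(tert-butyldimethylsilyloxy)-1-[4-(tert-butyldimethylsilyloxy)-3,5-dimethoxyphenyl]-2-{4-[3-(tert-butyldimethylsilyloxy)propyl]-2-methoxyphenoxy}propan-1-ol | COc1cc(CCCO[Si](C)(C)C(C)(C)C)ccc1O[C@@H](CO[Si](C)(C)C(C)(C)C)[C@@H](O)c1cc(OC)c(O[Si](C)(C)C(C)(C)C)c(OC)c1
F4 | step 8 | (S)-3-(tert-butyldimethylsilyloxy)-1-[4-(tert-butyldimethylsilyloxy)-3,5-dimethoxyphenyl]-2-{4-[3-(tert-butyldimethylsilyloxy)propyl]-2-methoxyphenoxy}propan-1-one | COc1cc(CCCO[Si](C)(C)C(C)(C)C)ccc1O[C@@H](CO[Si](C)(C)C(C)(C)C)C(=O)c1cc(OC)c(O[Si](C)(C)C(C)(C)C)c(OC)c1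
F5 | step 9 | (1S,2S)-1-(4-hydroxy-3,5-dimethoxyphenyl)-2-[4-(3-hydroxypropyl)-2-methoxyphenoxy]propane-1,3-diol | COc1cc(CCCO)ccc1O[C@@H](CO)[C@@H](O)c1cc(OC)c(O)c(OC)c1
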